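All runs come from a simulation for substances that don't exist, noise included.

If you repeat this run, weigh the impurity against the enzyme before you watch anything else. The step enzyme + impurity -> spent catalyst takes them one to one, so equal charges are the zero of your scale. This flask's value, 0.350, is one minus the impurity charge over the enzyme charge, the surviving share. Here the impurity charge is smaller than the enzyme charge, so the impurity is the limiting reagent of that step.

| flask | substrate | enzyme | impurity | remark | time |
|---|---|---|---|---|---|
| blue | 10 mM | 2 µM | 0.65 µM | run made earlier |  |
| grey | 10 mM | 2 µM | 2.6 µM | run made earlier |  |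
| green | 15 mM | 2 µM | 1.3 µM | run made earlier |  |
| flask | 10 mM | 2.0 µM | 1.3 µM |  | 50 min |

- blue (time / min: target / %, self-condensation product / %, substrate / %): 8.00: 19, 19, 66; 15.0: 28, 28, 45; 25.0: 41, 31, 31; 30.0: 44, 33, 22
- grey (time / min: target / %, self-condensation product / %, substrate / %): 8.00: 8, 20, 70; 15.0: 9, 34, 61; 25.0: 13, 44, 49; 30.0: 11, 46, 41
- green (time / min: target / %, self-condensation product / %, substrate / %): 8.00: 12, 24, 61; 15.0: 13, 40, 46; 25.0: 16, 47, 31; 30.0: 23, 52, 29

(readings scatter by 2 percentage points)

- a species is counted by the substrate in it: one self-condensation product counts as two
- what was read earlier has a scatter of 2 percentage points, one standard deviation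
- reactions considered so far: 2 substrate -> self-condensation product; substrate + enzyme <-> complex; complex -> enzyme + target; enzyme + impurity -> spent catalyst

1. concentration of target at 50 min, in mM
2. concentration of self-condensation product at 50 min, in mM
3. concentration of substrate at 50 min, in mM

Two runs bracket this flask. The grey run is the low end. Its impurity charge exceeds its enzyme charge, so its share is −0.300, below the zero. Its target reads 8.00% of the charge at 8.00 min and 11.0% at 30.0 min, a burst that then stalls.

The blue run is the high end, with a share of 0.675. Its target readings rise by 0.0107 min⁻¹ of the charge between 15.0 min and 30.0 min. Run that gain for 50 min on top of the last grey reading and your estimate is 0.643 of the charge.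

This flask's share lies lower than blue's, so I scale the gain by the share and commit to 0.387 of the charge as target. This is rough: while that gain was read, substrate in the blue run went from 45% to 22% of the charge.

The forecast, lower than mine on target, gives 3.4 mM of target, 2.4 mM of self-condensation product and 1.8 mM of substrate, holding that “the impurity titrates enzyme about 1:1 within several minutes”.

The flask gives 3.80 mM of target, which is 38.0% of the charge, with 2.18 mM of self-condensation product and 1.85 mM of substrate.

    2 substrate → self-condensation product (k = 1.90 M⁻¹ min⁻¹)
    substrate + enzyme ⇌ complex (K = 210 M⁻¹, k = 1.30 × 10⁵ M⁻¹ min⁻¹)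
    complex → enzyme + target (k = 230 min⁻¹)
    enzyme + impurity → spent catalyst (k = 3.70 × 10⁵ M⁻¹ min⁻¹)

At 50.0 min, this flask has 0.0110% of its impurity charge left and 65.0% of its catalyst charge as spent catalyst, while enzyme at 27.3% and complex at 7.74% add up to 35.0%, against a surviving share of 0.350. A neighbouring flask with 5.2 × 10⁻⁴ mM of impurity, all else equal, has a share of 0.740. At 50.0 min it holds 74.0% of its catalyst as enzyme and complex, and it ends at 5.66 mM of target.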